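The 2,5-dihydrofuran ring of the furanoid end group (O–C8–C7=C6–C5, carotenoid numbering; C5 carries the ring methyl, C8 the butenolide) is cut across both O–C8 and C7=C6. This leads back to an α-ketol, a 2,2,6,6-tetrasubstituted cyclohexanone with the tertiary C5–OH next to the C6 carbonyl, and an alkenylphosphonium salt that brings C7 and C8. One base-mediated operation (oxa-Michael addition, then intramolecular Wittig reaction) closes the ring, makes the ring-fusion alkene and sets C8 with an alkynyl handle. The handle is grown into the butenolide and condensed with a polyenynal carrying the acetylenic ring. All stereocentres derive from one catalytic ketone reduction.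

Key step: step 8

Remark on labels: C1–C8 are the carotenoid numbers of the furanoid end group (C1 = CMe2, C3 = carbinol carbon, C5 = methyl-bearing O-substituted carbon, C6 = ring-fusion alkene carbon, C7 = ring CH=, C8 = O–CH); TBS = tert-butyldimethylsilyl.
Assumption: the (S,S)-configured catalyst of step 1 is taken to give the (4S)-alcohol by the usual transition-state model; if the sense is opposite, the (R,R)-catalyst is used.

Step 1
Reactants: 1 2,6,6-trimethylcyclohex-2-ene-1,4-dione (ketoisophorone)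
Product: 2 (4S)-4-hydroxy-2,6,6-trimethylcyclohex-2-en-1-one
Conditions: RuCl[(S,S)-TsDPEN](p-cymene) (cat.), KOH (cat.), i-PrOH, rt
Reagents that add atoms: none
Why: Asymmetric transfer hydrogenation (Noyori type) should reduce only the less hindered C4 carbonyl (C1 is flanked by the quaternary carbon and the methyl-bearing alkene carbon), and the chiral ruthenium hydride sets the (4S)-carbinol, the one stereocentre that comes from a catalyst.

Step 2
Reactants: 2 (4S)-4-hydroxy-2,6,6-trimethylcyclohex-2-en-1-one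
Product: 3 (4S)-4-(TBS-oxy)-2,6,6-trimethylcyclohex-2-en-1-one
Conditions: TBSCl, imidazole, DMF, rt
Reagents that add atoms: tert-butyldimethylsilyl chloride CC(C)(C)[Si](C)(C)Cl
Why: Standard silylation of a secondary alcohol gives a bulky ether that steers step 3 and survives all later base, hydride and palladium steps.

Step 3
Reactants: 3 (4S)-4-(TBS-oxy)-2,6,6-trimethylcyclohex-2-en-1-one
Product: 4 (1R,5S,6R)-5-(TBS-oxy)-1,3,3-trimethyl-7-oxabicyclo[4.1.0]heptan-2-one (epoxide trans to the silyloxy group)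
Conditions: 30% aq. H2O2, NaOH (cat.), MeOH, 0 °C
Reagents that add atoms: hydrogen peroxide OO
Why: Weitz–Scheffer nucleophilic epoxidation: hydroperoxide should add to the enone β-carbon anti to the adjacent silyloxy group, so the epoxide oxygen, and with it the future tertiary C5–O stereocentre, is set trans to the C3 oxygen by substrate control.

Step 4
Reactants: 4 (1R,5S,6R)-5-(TBS-oxy)-1,3,3-trimethyl-7-oxabicyclo[4.1.0]heptan-2-one
Product: 5 (2R,4S)-4-(TBS-oxy)-2,6,6-trimethylcyclohexane-1,2-diol as a mixture of C1 epimers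
Conditions: LiAlH4, THF, 0 °C to rt
Reagents that add atoms: none
Why: LiAlH4 reduces the ketone and opens the epoxide by SN2 hydride attack at the secondary carbon in the trans-diaxial (Fürst–Plattner) sense, so the tertiary C–O bond and its configuration are kept; the new secondary carbinol is erased in step 5.

Step 5
Reactants: 5 (2R,4S)-4-(TBS-oxy)-2,6,6-trimethylcyclohexane-1,2-diol
Product: 6 (2R,4S)-4-(TBS-oxy)-2-hydroxy-2,6,6-trimethylcyclohexan-1-one
Conditions: (COCl)2, DMSO, CH2Cl2, −78 °C; Et3N, −78 to 0 °C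
Reagents that add atoms: none
Why: Swern oxidation converts the secondary alcohol into the ketone while the tertiary alcohol cannot be oxidised, giving the α-ketol without touching either stereocentre.

Step 6
Reactants: 7 tert-butyldimethyl(prop-2-yn-1-yloxy)silane; 8 (E)-1,2-dichloroethene (excess)
Product: 9 (E)-tert-butyl[(5-chloropent-4-en-2-yn-1-yl)oxy]dimethylsilane
Conditions: Pd(PPh3)4 (cat.), CuI (cat.), n-BuNH2, Et2O, rt
Reagents that add atoms: none
Why: Sonogashira coupling with an excess of the dihalide stops at mono-alkynylation and retains the alkene geometry.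

Step 7
Reactants: 9 (E)-tert-butyl[(5-chloropent-4-en-2-yn-1-yl)oxy]dimethylsilane
Product: 10 (E)-{5-(TBS-oxy)pent-1-en-3-yn-1-yl}triphenylphosphonium chloride
Conditions: PPh3, Pd2(dba)3 (cat.), toluene, 100 °C
Reagents that add atoms: triphenylphosphine c1ccc(cc1)P(c1ccccc1)c1ccccc1
Why: Palladium-catalysed C–P coupling (quaternisation of PPh3 by an alkenyl halide): the alkyne-activated C–Cl bond should add oxidatively to zerovalent palladium and reductive elimination releases the alkenylphosphonium salt; its alkene geometry is lost in step 8.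

Step 8
Reactants: 6 (2R,4S)-4-(TBS-oxy)-2-hydroxy-2,6,6-trimethylcyclohexan-1-one; 10 (E)-{5-(TBS-oxy)pent-1-en-3-yn-1-yl}triphenylphosphonium chloride
Product: 14 (2R,6S,7aR)-6-(TBS-oxy)-2-[3-(TBS-oxy)prop-1-yn-1-yl]-4,4,7a-trimethyl-2,4,5,6,7,7a-hexahydro-1-benzofuran, via sodium alkoxide 11 (not isolated), via oxido ylide 12 (not isolated), via oxaphosphetane 13 (not isolated)
Conditions: NaH (1.05 equiv), THF, 0 °C to rt; then 10, DMF, rt to 50 °C
Reagents that add atoms: none
Why: NaH turns the tertiary C5–OH into its alkoxide, which adds to the β-carbon (C8) of the alkenylphosphonium salt (oxa-Michael addition, forming O–C8) to give a β-oxido ylide whose carbanion C7 attacks the neighbouring C6 ketone, and collapse of the oxaphosphetane with loss of Ph3PO leaves the C6=C7 bond. The closest known reaction type is the Schweizer 2,5-dihydrofuran synthesis from α-hydroxy ketones and vinylphosphonium salts, and intramolecular Wittig-type olefination of such hindered 2-oxy-2,6,6-trimethylcyclohexanones by an oxygen-tethered phosphorus carbanion is established chemistry. The five-membered ring O–C8–C7–C6–C5 is closed by 5-exo-trig attack of C7 on the C6 carbonyl. C8 is the only new stereocentre: the oxa-Michael step is reversible and the slow Wittig closure onto the doubly neopentyl ketone selects; in the only chair free of a syn-diaxial methyl/methyl clash the C5–O tether is axial, so the oxaphosphetane must be cis-fused, with its oxygen and therefore PPh3 on C7 on the face of the C5 methyl group, and the alkynyl group on C8 takes the position anti to PPh3, that is trans to the C5 methyl (8R). The step needs 1,4- over 1,6-addition to the enyne and ring closure faster than α-ketol rearrangement: alkoxide addition at the alkyne terminus is also reversible and cannot be followed by a five-membered Wittig closure, so material should funnel through the C8 adduct.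

Step 9
Reactants: 14 (2R,6S,7aR)-6-(TBS-oxy)-2-[3-(TBS-oxy)prop-1-yn-1-yl]-4,4,7a-trimethyl-2,4,5,6,7,7a-hexahydro-1-benzofuran
Product: 15 3-[(2R,6S,7aR)-6-(TBS-oxy)-4,4,7a-trimethyl-2,4,5,6,7,7a-hexahydro-1-benzofuran-2-yl]prop-2-yn-1-ol
Conditions: HF·pyridine, pyridine, THF, 0 °C
Reagents that add atoms: none
Why: Buffered fluoride cleaves the unhindered primary propargylic silyl ether much faster than the secondary one, and the pyridine buffer protects the acid-sensitive allylic ether at C8.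

Step 10
Reactants: 15 3-[(2R,6S,7aR)-6-(TBS-oxy)-4,4,7a-trimethyl-2,4,5,6,7,7a-hexahydro-1-benzofuran-2-yl]prop-2-yn-1-ol
Product: 17 (2Z)-3-iodo-3-[(2R,6S,7aR)-6-(TBS-oxy)-4,4,7a-trimethyl-2,4,5,6,7,7a-hexahydro-1-benzofuran-2-yl]prop-2-en-1-ol, via cyclic alkenylaluminate 16 (not isolated)
Conditions: NaAlH2(OCH2CH2OMe)2 (Red-Al), THF, 0 °C to rt; then I2, THF, −78 °C
Reagents that add atoms: iodine II
Why: Hydroxyl-directed trans-hydroalumination of the propargylic alcohol places aluminium on the alkyne carbon remote from the hydroxyl group (the one attached to C8), and iodinolysis with retention should give the (Z)-3-iodoallylic alcohol; C8 is not involved.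

Step 11
Reactants: 17 (2Z)-3-iodo-3-[(2R,6S,7aR)-6-(TBS-oxy)-4,4,7a-trimethyl-2,4,5,6,7,7a-hexahydro-1-benzofuran-2-yl]prop-2-en-1-ol
Product: 18 3-[(2R,6S,7aR)-6-(TBS-oxy)-4,4,7a-trimethyl-2,4,5,6,7,7a-hexahydro-1-benzofuran-2-yl]furan-2(5H)-one
Conditions: PdCl2(PPh3)2 (cat.), CO (1 atm), Et3N, MeCN, 40 °C
Reagents that add atoms: carbon monoxide [C-]#[O+]
Why: Palladium-catalysed carbonylative lactonisation: oxidative addition into the C–I bond, CO insertion and capture of the acylpalladium by the cis-disposed CH2OH give the α-substituted butenolide.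

Step 12
Reactants: 3 (4S)-4-(TBS-oxy)-2,6,6-trimethylcyclohex-2-en-1-one
Product: 20 (4R)-4-(TBS-oxy)-2,6,6-trimethylcyclohex-1-en-1-yl trifluoromethanesulfonate, via lithium enolate 19 (not isolated)
Conditions: LiBH(s-Bu)3 (L-Selectride), THF, −78 °C; then PhNTf2, −78 to 0 °C
Reagents that add atoms: N-phenylbis(trifluoromethanesulfonimide) O=S(=O)(N(c1ccccc1)S(=O)(=O)C(F)(F)F)C(F)(F)F
Why: Conjugate reduction of the β-unsubstituted, carbonyl-hindered enone gives one regiodefined enolate, which is O-triflated (reductive triflation); the carbinol stereocentre is untouched and becomes (R) only by a change of priorities.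

Step 13
Reactants: 20 (4R)-4-(TBS-oxy)-2,6,6-trimethylcyclohex-1-en-1-yl trifluoromethanesulfonate; 21 (2E)-3-methylpent-2-en-4-yn-1-ol
Product: 22 (2E)-5-[(4R)-4-(TBS-oxy)-2,6,6-trimethylcyclohex-1-en-1-yl]-3-methylpent-2-en-4-yn-1-ol
Conditions: Pd(PPh3)4 (cat.), CuI (cat.), i-Pr2NH, DMF, rt
Reagents that add atoms: none
Why: Sonogashira coupling of the enol triflate with the terminal alkyne tolerates the free allylic alcohol and keeps the E alkene of 21.

Step 14
Reactants: 22 (2E)-5-[(4R)-4-(TBS-oxy)-2,6,6-trimethylcyclohex-1-en-1-yl]-3-methylpent-2-en-4-yn-1-ol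
Product: 24 {(2E)-5-[(4R)-4-(TBS-oxy)-2,6,6-trimethylcyclohex-1-en-1-yl]-3-methylpent-2-en-4-yn-1-yl}triphenylphosphonium bromide, via allylic bromide 23 (not isolated)
Conditions: CBr4, PPh3, CH2Cl2, 0 °C; then PPh3, MeCN, rt
Reagents that add atoms: carbon tetrabromide BrC(Br)(Br)Br; triphenylphosphine c1ccc(cc1)P(c1ccccc1)c1ccccc1
Why: Appel bromination of the primary allylic alcohol under neutral conditions, then SN2 quaternisation of PPh3, gives the C5 Wittig salt without acid that could cleave the silyl ether.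

Step 15
Reactants: 24 {(2E)-5-[(4R)-4-(TBS-oxy)-2,6,6-trimethylcyclohex-1-en-1-yl]-3-methylpent-2-en-4-yn-1-yl}triphenylphosphonium bromide; 25 (2E)-4,4-dimethoxybut-2-enal (fumaraldehyde mono(dimethyl acetal))
Product: 28 (2E,4E,6E)-9-[(4R)-4-(TBS-oxy)-2,6,6-trimethylcyclohex-1-en-1-yl]-7-methylnona-2,4,6-trien-8-ynal, via phosphonium ylide 26 (not isolated), via dimethyl acetal 27 (not isolated)
Conditions: NaN(SiMe3)2, THF, −78 °C; 25, −78 to 0 °C; aq. oxalic acid, THF, rt; I2 (cat.), CH2Cl2, daylight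
Reagents that add atoms: none
Why: Wittig olefination of the semi-stabilised allylic ylide with the free aldehyde of 25 forms the new C=C bond as an E/Z mixture, mild acid unmasks the aldehyde, and iodine-catalysed equilibration should bring the triene to the all-E form.

Step 16
Reactants: 28 (2E,4E,6E)-9-[(4R)-4-(TBS-oxy)-2,6,6-trimethylcyclohex-1-en-1-yl]-7-methylnona-2,4,6-trien-8-ynal; 29 2-(triphenylphosphoranylidene)propanal
Product: 30 (2E,4E,6E,8E)-11-[(4R)-4-(TBS-oxy)-2,6,6-trimethylcyclohex-1-en-1-yl]-2,9-dimethylundeca-2,4,6,8-tetraen-10-ynal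
Conditions: toluene, 80 °C
Reagents that add atoms: none
Why: Wittig reaction of a stabilised ylide is E-selective and stops after one homologation because the α-methyl enal formed is much less electrophilic than 28.

Step 17
Reactants: 18 3-[(2R,6S,7aR)-6-(TBS-oxy)-4,4,7a-trimethyl-2,4,5,6,7,7a-hexahydro-1-benzofuran-2-yl]furan-2(5H)-one; 30 (2E,4E,6E,8E)-11-[(4R)-4-(TBS-oxy)-2,6,6-trimethylcyclohex-1-en-1-yl]-2,9-dimethylundeca-2,4,6,8-tetraen-10-ynal
Product: 33 bis-TBS ether of the target (both secondary hydroxy groups silylated), via silyloxyfuran 31 (not isolated), via silylated aldol adduct 32 (not isolated)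
Conditions: TBSOTf, i-Pr2NEt, CH2Cl2, 0 °C to rt; then DBU, rt
Reagents that add atoms: none
Why: Vinylogous Mukaiyama aldol addition of the 2-silyloxyfuran formed in the flask (attack through the furan 5-position on the silyl-activated aldehyde) followed by DBU-induced E1cB loss of silanolate should give the thermodynamically preferred (Z)-ylidenebutenolide; the two transient stereocentres of the adduct disappear and C8 is not acidified.

Step 18
Reactants: 33 bis-TBS ether of the target
Product: 34 target CNP0300047.2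
Conditions: Bu4NF, AcOH, THF, 0 °C to rt
Reagents that add atoms: none
Why: Fluoride-mediated cleavage of both secondary silyl ethers, buffered with acetic acid to spare the ylidenebutenolide and the allylic ether at C8, releases the diol without touching any stereocentre.

Compound list
1 | 2,6,6-trimethylcyclohex-2-ene-1,4-dione (ketoisophorone) | CC1=CC(=O)CC(C)(C)C1=O | starting material
2 | (4S)-4-hydroxy-2,6,6-trimethylcyclohex-2-en-1-one | CC1=C[C@@H](O)CC(C)(C)C1=O | intermediate
3 | (4S)-4-(TBS-oxy)-2,6,6-trimethylcyclohex-2-en-1-one | CC1=C[C@@H](O[Si](C)(C)C(C)(C)C)CC(C)(C)C1=O | intermediate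
4 | (1R,5S,6R)-5-(TBS-oxy)-1,3,3-trimethyl-7-oxabicyclo[4.1.0]heptan-2-one | O=C1C(C)(C)C[C@H](O[Si](C)(C)C(C)(C)C)[C@H]2O[C@@]12C | intermediate
5 | (2R,4S)-4-(TBS-oxy)-2,6,6-trimethylcyclohexane-1,2-diol, C1 epimers | OC1C(C)(C)C[C@H](O[Si](C)(C)C(C)(C)C)C[C@@]1(C)O | intermediate
6 | (2R,4S)-4-(TBS-oxy)-2-hydroxy-2,6,6-trimethylcyclohexan-1-one | O=C1C(C)(C)C[C@H](O[Si](C)(C)C(C)(C)C)C[C@@]1(C)O | intermediate
7 | tert-butyldimethyl(prop-2-yn-1-yloxy)silane | C#CCO[Si](C)(C)C(C)(C)C | starting material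
8 | (E)-1,2-dichloroethene | Cl/C=C/Cl | starting material
9 | (E)-tert-butyl[(5-chloropent-4-en-2-yn-1-yl)oxy]dimethylsilane | Cl/C=C/C#CCO[Si](C)(C)C(C)(C)C | intermediate
10 | (E)-{5-(TBS-oxy)pent-1-en-3-yn-1-yl}triphenylphosphonium chloride | [Cl-].CC(C)(C)[Si](C)(C)OCC#C/C=C/[P+](c1ccccc1)(c1ccccc1)c1ccccc1 | intermediate
11 | sodium alkoxide of 6 | O=C1C(C)(C)C[C@H](O[Si](C)(C)C(C)(C)C)C[C@@]1(C)[O-].[Na+] | intermediate (not isolated)
12 | β-oxido ylide: 6 O-alkylated at the tertiary oxygen by the 5-(TBS-oxy)-1-(triphenylphosphoranylidene)pent-3-yn-2-yl group, interconverting C8 epimers | O=C1C(C)(C)C[C@H](O[Si](C)(C)C(C)(C)C)C[C@@]1(C)OC(C#CCO[Si](C)(C)C(C)(C)C)C=P(c1ccccc1)(c1ccccc1)c1ccccc1 | intermediate (not isolated)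
13 | cis-fused oxaphosphetane from attack of C7 on the C6 carbonyl (PPh3 on C7 syn to the C5 methyl and anti to the alkynyl group on C8) | CC(C)(C)[Si](C)(C)OCC#C[C@@H]1O[C@]2(C)C[C@@H](O[Si](C)(C)C(C)(C)C)CC(C)(C)[C@@]23OP(c4ccccc4)(c4ccccc4)(c4ccccc4)[C@@H]13 | intermediate (not isolated)
14 | (2R,6S,7aR)-6-(TBS-oxy)-2-[3-(TBS-oxy)prop-1-yn-1-yl]-4,4,7a-trimethyl-2,4,5,6,7,7a-hexahydro-1-benzofuran | CC(C)(C)[Si](C)(C)OCC#C[C@H]1C=C2C(C)(C)C[C@H](O[Si](C)(C)C(C)(C)C)C[C@@]2(C)O1 | intermediate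
15 | 3-[(2R,6S,7aR)-6-(TBS-oxy)-4,4,7a-trimethyl-2,4,5,6,7,7a-hexahydro-1-benzofuran-2-yl]prop-2-yn-1-ol | OCC#C[C@H]1C=C2C(C)(C)C[C@H](O[Si](C)(C)C(C)(C)C)C[C@@]2(C)O1 | intermediate
16 | sodium 2,2-bis(2-methoxyethoxy)-2,5-dihydro-1,2-oxaluminol-2-uide carrying the hexahydrobenzofuranyl group on C3 | [Na+].COCCO[Al-]1(OCCOC)OCC=C1[C@H]1C=C2C(C)(C)C[C@H](O[Si](C)(C)C(C)(C)C)C[C@@]2(C)O1 | intermediate (not isolated)
17 | (2Z)-3-iodo-3-[(2R,6S,7aR)-6-(TBS-oxy)-4,4,7a-trimethyl-2,4,5,6,7,7a-hexahydro-1-benzofuran-2-yl]prop-2-en-1-ol | OC/C=C(\I)[C@H]1C=C2C(C)(C)C[C@H](O[Si](C)(C)C(C)(C)C)C[C@@]2(C)O1 | intermediate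
18 | 3-[(2R,6S,7aR)-6-(TBS-oxy)-4,4,7a-trimethyl-2,4,5,6,7,7a-hexahydro-1-benzofuran-2-yl]furan-2(5H)-one | O=C1OCC=C1[C@H]1C=C2C(C)(C)C[C@H](O[Si](C)(C)C(C)(C)C)C[C@@]2(C)O1 | intermediate
19 | lithium (4R)-4-(TBS-oxy)-2,6,6-trimethylcyclohex-1-en-1-olate | CC1=C([O-])C(C)(C)C[C@H](O[Si](C)(C)C(C)(C)C)C1.[Li+] | intermediate (not isolated)
20 | (4R)-4-(TBS-oxy)-2,6,6-trimethylcyclohex-1-en-1-yl trifluoromethanesulfonate | CC1=C(OS(=O)(=O)C(F)(F)F)C(C)(C)C[C@H](O[Si](C)(C)C(C)(C)C)C1 | intermediate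
21 | (2E)-3-methylpent-2-en-4-yn-1-ol | C#C/C(C)=C/CO | starting material
22 | (2E)-5-[(4R)-4-(TBS-oxy)-2,6,6-trimethylcyclohex-1-en-1-yl]-3-methylpent-2-en-4-yn-1-ol | CC1=C(C#C/C(C)=C/CO)C(C)(C)C[C@H](O[Si](C)(C)C(C)(C)C)C1 | intermediate
23 | allylic bromide of 22 | CC1=C(C#C/C(C)=C/CBr)C(C)(C)C[C@H](O[Si](C)(C)C(C)(C)C)C1 | intermediate (not isolated)
24 | {(2E)-5-[(4R)-4-(TBS-oxy)-2,6,6-trimethylcyclohex-1-en-1-yl]-3-methylpent-2-en-4-yn-1-yl}triphenylphosphonium bromide | [Br-].CC1=C(C#C/C(C)=C/C[P+](c2ccccc2)(c2ccccc2)c2ccccc2)C(C)(C)C[C@H](O[Si](C)(C)C(C)(C)C)C1 | intermediate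
25 | (2E)-4,4-dimethoxybut-2-enal | COC(OC)/C=C/C=O | starting material
26 | phosphonium ylide of 24 | CC1=C(C#C/C(C)=C/C=P(c2ccccc2)(c2ccccc2)c2ccccc2)C(C)(C)C[C@H](O[Si](C)(C)C(C)(C)C)C1 | intermediate (not isolated)
27 | dimethyl acetal of 28 (drawn all-E; formed as E/Z mixture at the new C=C bond) | CC1=C(C#C/C(C)=C/C=C/C=C/C(OC)OC)C(C)(C)C[C@H](O[Si](C)(C)C(C)(C)C)C1 | intermediate (not isolated)
28 | (2E,4E,6E)-9-[(4R)-4-(TBS-oxy)-2,6,6-trimethylcyclohex-1-en-1-yl]-7-methylnona-2,4,6-trien-8-ynal | CC1=C(C#C/C(C)=C/C=C/C=C/C=O)C(C)(C)C[C@H](O[Si](C)(C)C(C)(C)C)C1 | intermediate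
29 | 2-(triphenylphosphoranylidene)propanal | CC(C=O)=P(c1ccccc1)(c1ccccc1)c1ccccc1 | starting material
30 | (2E,4E,6E,8E)-11-[(4R)-4-(TBS-oxy)-2,6,6-trimethylcyclohex-1-en-1-yl]-2,9-dimethylundeca-2,4,6,8-tetraen-10-ynal | CC1=C(C#C/C(C)=C/C=C/C=C/C=C(C)/C=O)C(C)(C)C[C@H](O[Si](C)(C)C(C)(C)C)C1 | intermediate
31 | 2-(TBS-oxy)furan carrying the hexahydrobenzofuranyl group of 18 at its 3-position | CC(C)(C)[Si](C)(C)Oc1occc1[C@H]1C=C2C(C)(C)C[C@H](O[Si](C)(C)C(C)(C)C)C[C@@]2(C)O1 | intermediate (not isolated)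
32 | O-silylated vinylogous aldol adduct of 18 and 30 (epimers at the two new centres) | CC1=C(C#C/C(C)=C/C=C/C=C/C=C(C)/C(O[Si](C)(C)C(C)(C)C)C2OC(=O)C([C@H]3C=C4C(C)(C)C[C@H](O[Si](C)(C)C(C)(C)C)C[C@@]4(C)O3)=C2)C(C)(C)C[C@H](O[Si](C)(C)C(C)(C)C)C1 | intermediate (not isolated)
33 | bis-TBS ether of the target | CC1=C(C#C/C(C)=C/C=C/C=C/C=C(C)/C=C2/C=C([C@H]3C=C4C(C)(C)C[C@H](O[Si](C)(C)C(C)(C)C)C[C@@]4(C)O3)C(=O)O2)C(C)(C)C[C@H](O[Si](C)(C)C(C)(C)C)C1 | intermediate
34 | target CNP0300047.2, (3S,5R,8R,3′R) | CC1=C(C#C/C(C)=C/C=C/C=C/C=C(C)/C=C2/C=C([C@H]3C=C4C(C)(C)C[C@H](O)C[C@@]4(C)O3)C(=O)O2)C(C)(C)C[C@H](O)C1 | target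

Total step count: 18 steps. Longest linear sequence: 11 steps (steps 1–5, 8–11, 17, 18).

Steps most likely to fail

Step 8 (key step). The Wittig closure onto the doubly neopentyl ketone may be so slow that the alkoxide undergoes α-ketol rearrangement or the ylide is quenched. Alkoxide addition may also divert to the alkyne terminus, or the oxido ylide may cyclise before its C8 epimers equilibrate, which would erode the facial selectivity at C8. The fallback sets out from 6. Heating with Ph3P=C=C=O in toluene (O-acylation, then intramolecular Wittig reaction) should give the butenolide (6S,7aR)-6-(TBS-oxy)-4,4,7a-trimethyl-5,6,7,7a-tetrahydro-1-benzofuran-2(4H)-one F1. Reduction with i-Bu2AlH at −78 °C and acetylation in the same flask (Ac2O, pyridine, DMAP) should give the lactol acetate F2. The oxocarbenium ion released from F2 by BF3·OEt2 is trapped at C8 by the lithium acetylide of 7, lithium 3-(TBS-oxy)prop-1-yn-1-ide F3 (from 7 and n-BuLi, THF, −78 °C). This route has weaker control at C8, so the epimers would be separated by chromatography before it comes back to the route at 14.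

Step 7. Oxidative addition of the alkenyl chloride or reductive elimination of the phosphonium salt may be too slow, and the enyne may oligomerise at the temperature needed. The fallback sets out from 7. Its lithium acetylide (F3 above) is formylated with DMF to 4-(TBS-oxy)but-2-ynal F4. Wittig bromomethylenation with Ph3P=CHBr (from (bromomethyl)triphenylphosphonium bromide and KOt-Bu) gives 5-bromo-1-(TBS-oxy)pent-4-en-2-yne F5 (Z-rich; the geometry is irrelevant). Palladium-catalysed quaternisation of PPh3, which is established for alkenyl bromides, gives {5-(TBS-oxy)pent-1-en-3-yn-1-yl}triphenylphosphonium bromide F6. F6 takes the place of 10 in step 8, and the fallback comes back to the route at 14.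

Step 17. The silyl triflate may ionise the allylic C8–O bond next to the electron-rich silyloxyfuran (ring opening or loss of C8 configuration), and the polyenal may react sluggishly or decompose. The fallback sets out from 18 (with 30) and avoids any Lewis acid. Deprotonation of 18 with LiN(SiMe3)2 in THF at −78 °C and addition of 30 gives the γ-(1-hydroxyalkyl)butenolide aldol adducts F7. Mesylation (MsCl, Et3N) gives the mesylates F8, and DBU-induced elimination should give the (Z)-ylidenebutenolide. The fallback comes back to the route at 33.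

Further compounds
F1 | step 8 | (6S,7aR)-6-(TBS-oxy)-4,4,7a-trimethyl-5,6,7,7a-tetrahydro-1-benzofuran-2(4H)-one | O=C1C=C2C(C)(C)C[C@H](O[Si](C)(C)C(C)(C)C)C[C@@]2(C)O1
F2 | step 8 | (6S,7aR)-6-(TBS-oxy)-4,4,7a-trimethyl-2,4,5,6,7,7a-hexahydro-1-benzofuran-2-yl acetate, C2 epimers | CC(=O)OC1C=C2C(C)(C)C[C@H](O[Si](C)(C)C(C)(C)C)C[C@@]2(C)O1
F3 | step 8 | lithium 3-(TBS-oxy)prop-1-yn-1-ide | [Li+].[C-]#CCO[Si](C)(C)C(C)(C)C
F4 | step 7 | 4-(TBS-oxy)but-2-ynal | O=CC#CCO[Si](C)(C)C(C)(C)C
F5 | step 7 | 5-bromo-1-(TBS-oxy)pent-4-en-2-yne, Z-rich | Br/C=C\C#CCO[Si](C)(C)C(C)(C)C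
F6 | step 7 | {5-(TBS-oxy)pent-1-en-3-yn-1-yl}triphenylphosphonium bromide, geometry mixture | [Br-].CC(C)(C)[Si](C)(C)OCC#CC=C[P+](c1ccccc1)(c1ccccc1)c1ccccc1
F7 | step 17 | γ-(1-hydroxyalkyl)butenolide aldol adducts of 18 and 30, epimers at the two new centres | CC1=C(C#C/C(C)=C/C=C/C=C/C=C(C)/C(O)C2OC(=O)C([C@H]3C=C4C(C)(C)C[C@H](O[Si](C)(C)C(C)(C)C)C[C@@]4(C)O3)=C2)C(C)(C)C[C@H](O[Si](C)(C)C(C)(C)C)C1
F8 | step 17 | methanesulfonates of F7 | CC1=C(C#C/C(C)=C/C=C/C=C/C=C(C)/C(OS(C)(=O)=O)C2OC(=O)C([C@H]3C=C4C(C)(C)C[C@H](O[Si](C)(C)C(C)(C)C)C[C@@]4(C)O3)=C2)C(C)(C)C[C@H](O[Si](C)(C)C(C)(C)C)C1
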